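**The vessel.** A closed, stirred vessel holds starting material and second substrate at equal charge under gas held at saturation, and we want to know what stands at 8.0 d and which option pays.

- beta: starting material 0.033 M; second substrate 0.033 M; gas 4.5 mM (held); the very flask that is asked about, followed so far
- flask: starting material 0.033 M; second substrate 0.0330 M; gas 4.5 mM (held); time 8.0 d

beta run (percent of the starting material charged)

| time / d | target / % |
|---|---|
| 0.500 | 7.3 |
| 1.04 | 13.5 |
| 1.67 | 18.3 |
| 3.00 | 23.5 |
| 6.00 | 26.2 |

(each reading ± 1 percentage point)

- target taken out counts as made
- the analysis behind the earlier runs scatters by 1 percentage point, standard deviation
- at the start none of the gas is in solution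
- additions bring no volume worth counting

- north-west: at 8.0 d add starting material, 50.0% of the amount charged, then wait 4.0 d
- south-east: at 8.0 d take out 90% of the target then present, then wait 4.0 d
- south: change nothing and wait 4.0 d more

- target, in percent of the starting material first charged, at 8.0 d
- what to do for the largest gain in target; "none" if nothing gains more than 2 percentage points (north-west / south-east / south / none)
- target present, with what was taken out counted in, in percent of the starting material first charged, after north-west
- target present, with what was taken out counted in, in percent of the starting material first charged, after south

**The oddity.** In the beta run the target reads 26.2% at 6.00 d and has gained just 2.7 percentage points since 3.00 d, yet by difference 73.8% of the starting material remains and the gas is held, with saturation at 4.5 mM. The target made, 8.65 mM, is more than the saturation concentration of gas, so gas must keep entering the solution.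

**The rule.** We take dissolved [gas] as the concentration that sets the order. It starts at zero, so the rise is not pseudo-first-order; once [gas] stands steady, it is a constant inside the rate, and the late step is pseudo-first-order each way, forward in [starting material] and back in [target]. At steady [gas] such a step stops at a plateau ratio, [target]/[starting material], read from the last beta reading as 0.355. This run cannot show that the second substrate stays out of the step; we commit to that reading. The target reached half its last reading by 1.04 d, a span that includes the rise of [gas], and 4.0 d is 3.85 times that span, so we expect the ratio to return after a disturbance.

**Our reckoning.** The target is then a share 26.2% of the pool of target plus starting material, so we expect that figure at 8.0 d and after waiting. Adding starting material makes the pool 150% of the first charge and gives 39.3%. Removal banks 23.6% and the remaining pool refills, for 43.6%, more than adding.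

**The forecast.** It gave 26.9%, 35.8% after north-west, less than our figure, 27% after waiting, and south-east: “Removal wins.”

**The result.** The flask gives 25.6% at 8.0 d, and south-east gains 17 points, against 12 points for north-west, where the target reaches 38.0%.

    gas ⇌ coupling partner, rate k1*(csat - [coupling partner]) (kL = 0.120 h⁻¹)
    second substrate + coupling partner ⇌ second product (K = 20.0 L mol⁻¹, k = 25.0 L mol⁻¹ h⁻¹)
    starting material + coupling partner ⇌ target (K = 81.0 L mol⁻¹, k = 19.0 L mol⁻¹ h⁻¹)
    coupling partner → decomposed reagent (k = 0.00710 h⁻¹)

At 8.00 d the coupling partner stood at 0.00425 M, close to the gas saturation, and the turning of second substrate into second product makes no difference to the target. The ratio 0.355 puts the target at 26.2% in a neighbour flask with 0.0083 M of starting material, a quarter of this charge, and that flask stood at 25.6% at 8.00 d.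

The numbers in the tables are calculated with constants of no real substance.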